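**Retrosynthetic overview**
- The plan rests on rings A and B. They form a trans-decalin whose four adjacent centres, C4 (quaternary, CH3 plus the ester carbon C18), C5 (H), C10 (quaternary, CH3) and C9 (H, side chain), show the relative pattern of a chair–chair polyene fold.
- C4–C5 and C9–C10 are cut together. Ring A and then ring B close in one cationic cascade from the acyclic epoxy diene allylsilane 15, which is built from geranyl acetate, methyl acetoacetate and Me3SiCH2MgCl. A Sharpless epoxide supplies the absolute configuration.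
- After the cascade the C3–OH is removed and C8 is hydrated through the α-epoxide. C6–O is installed by 1,5-hydrogen abstraction from the C18 alkoxy radical, which gives a transient ring C18–O–C6 that is oxidised to the lactone and opened to the hydroxy ester.
- Side chain: C11 aldehyde, vinyl, B-alkyl Suzuki coupling (C12–C13), Sharpless epoxide, invertive perhydrolysis (C13–OOH), glycol cleavage and methylenation, cross metathesis (C14=C15) with butenolide 49 (ring made separately), global desilylation.

Key step: step 11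

Remark on numbering: labdane numbers are used for C1–C20. C16 is the methyl on C13, C17 the carbon on C8, C18 the equatorial α carbon on C4, C19 the axial β methyl on C4, and C20 the methyl on C10. The butenolide is numbered O1'–C5', and C5' is bonded to C15.

Step 1
Reactants: 1 geranyl acetate
Product: 2 (2E,6E)-8-hydroxygeranyl acetate
Conditions: SeO2 (cat.), t-BuOOH, salicylic acid (cat.), CH2Cl2, 0 °C to rt
Reagents that add atoms: tert-butyl hydroperoxide (oxygen donor relayed by SeO2), CC(C)(C)OO
Why: Selenium dioxide allylic oxidation (ene reaction, then [2,3]-sigmatropic shift) prefers the electron-rich terminal alkene over the acetate-deactivated one and oxidises the methyl group trans to the chain, so the (E)-allylic alcohol should result.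

Step 2
Reactants: 2 (2E,6E)-8-hydroxygeranyl acetate
Product: 3 (2E)-5-[(2S,3S)-3-(hydroxymethyl)-3-methyloxiran-2-yl]-3-methylpent-2-enyl acetate
Conditions: Ti(O-i-Pr)4 (cat.), L-(+)-diethyl tartrate (cat.), t-BuOOH, 4 Å MS, CH2Cl2, −20 °C
Reagents that add atoms: tert-butyl hydroperoxide, CC(C)(C)OO
Why: Sharpless asymmetric epoxidation acts only on the alkene that carries the allylic OH, and with L-(+)-tartrate an (E)-2-methyl-2-alken-1-ol should give the (2S,3S)-epoxy alcohol, which sets future C3 and C4 with CH2OH trans to the chain.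

Step 3
Reactants: 3 epoxy alcohol acetate
Product: 4 (2E)-5-[(2S,3S)-3-(benzyloxymethyl)-3-methyloxiran-2-yl]-3-methylpent-2-enyl acetate
Conditions: BnBr, Ag2O, Bu4NI (cat.), CH2Cl2, rt, dark
Reagents that add atoms: benzyl bromide, BrCc1ccccc1
Why: Silver-oxide-promoted Williamson benzylation works without a free alkoxide, so Payne rearrangement of the epoxy alcohol and acetate transfer should not compete.

Step 4
Reactants: 4 benzyl ether acetate
Product: 5 (2E)-5-[(2S,3S)-3-(benzyloxymethyl)-3-methyloxiran-2-yl]-3-methylpent-2-en-1-ol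
Conditions: K2CO3 (cat.), MeOH, 0 °C to rt
Reagents that add atoms: none
Why: Base-catalysed transesterification removes only the acetate, because the epoxide and the benzyl ether are inert to methanolic carbonate at this temperature.

Step 5
Reactants: 5 allylic alcohol
Product: 7 (2S,3S)-2-(benzyloxymethyl)-3-[(3E)-5-bromo-3-methylpent-3-enyl]-2-methyloxirane, via allylic mesylate 6 (not isolated)
Conditions: MsCl, Et3N, THF, −40 °C; then LiBr, THF, 0 °C
Reagents that add atoms: lithium bromide, [Li+].[Br-]; methanesulfonyl chloride, CS(=O)(=O)Cl (kept in 6 only)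
Why: Mesylation and in situ Finkelstein-type SN2 displacement by bromide run under non-acidic conditions that keep the E alkene and the epoxide intact.

Step 6
Reactants: 7 allylic bromide; 8 methyl acetoacetate
Product: 10 methyl (6E)-9-[(2S,3S)-3-(benzyloxymethyl)-3-methyloxiran-2-yl]-7-methyl-3-oxonon-6-enoate, via acetoacetate dianion 9 (not isolated)
Conditions: 8, NaH, THF, 0 °C; n-BuLi, 0 °C; then 7, 0 °C; AcOH quench
Reagents that add atoms: sodium hydride, [Na+].[H-]; n-butyllithium, [Li]CCCC (counter-ions of 9 only)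
Why: In this acetoacetate dianion alkylation the more reactive terminal carbanion attacks the allylic bromide by SN2 much faster than it could open the trisubstituted epoxide, which joins C6 to C7.

Step 7
Reactants: 10 β-keto ester
Product: 11 methyl (2Z,6E)-9-[(2S,3S)-3-(benzyloxymethyl)-3-methyloxiran-2-yl]-3-(diethoxyphosphoryloxy)-7-methylnona-2,6-dienoate
Conditions: NaH, (EtO)2P(O)Cl, Et2O, 0 °C
Reagents that add atoms: diethyl chlorophosphate, CCOP(=O)(Cl)OCC
Why: O-Phosphorylation of the chelated sodium enolate of a β-keto ester should give the (Z)-enol phosphate, with phosphate and ester on the same side.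

Step 8
Reactants: 11 (Z)-enol phosphate; 12 (trimethylsilyl)methylmagnesium chloride
Product: 13 methyl (2Z,6E)-9-[(2S,3S)-3-(benzyloxymethyl)-3-methyloxiran-2-yl]-7-methyl-3-(trimethylsilylmethyl)nona-2,6-dienoate
Conditions: Ni(acac)2 (cat.), THF, 0 °C to rt
Reagents that add atoms: none
Why: Nickel-catalysed Kumada-type coupling of an enol phosphate goes with retention at the alkene, so CH2SiMe3 should end cis to the ester (C7 trans to C11), and this bulky Grignard reagent is slow towards the ester and the epoxide.

Step 9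
Reactants: 13 allylsilane ester
Product: 14 (2Z,6E)-9-[(2S,3S)-3-(benzyloxymethyl)-3-methyloxiran-2-yl]-7-methyl-3-(trimethylsilylmethyl)nona-2,6-dien-1-ol
Conditions: i-Bu2AlH, CH2Cl2, −78 °C; aq potassium sodium tartrate
Reagents that add atoms: none
Why: DIBAL-H reduces the conjugated ester to the allylic alcohol at low temperature, where the epoxide is not opened, and the non-acidic tartrate work-up avoids loss of the allylsilane.

Step 10
Reactants: 14 allylic alcohol
Product: 15 (2Z,6E)-epoxy diene allylsilane, the O-TBS ether of 14 (C18 as CH2OBn trans to the chain on the (3S,4S)-epoxide; C5=C10 E; C7 trans to C11 across C8=C9)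
Conditions: TBSCl, imidazole, CH2Cl2, 0 °C to rt
Reagents that add atoms: tert-butyldimethylsilyl chloride, CC(C)(C)[Si](C)(C)Cl
Why: Standard silylation under basic conditions masks O11 as a weakly Lewis-basic ether, and TBS is chosen because it carries no arene that the ruthenium tetroxide of step 19 could attack.

Step 11
Reactants: 15 epoxy diene allylsilane
Product: 16 18-benzyloxy-11-(tert-butyldimethylsilyloxy)-12,13,14,15,16-pentanorlabd-8(17)-en-3β-ol
Conditions: MeAlCl2, CH2Cl2, −78 °C; Et3N/MeOH, then H2O
Reagents that add atoms: none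
Why: MeAlCl2 binds the epoxide oxygen (helped by the neighbouring benzyl ether oxygen) and weakens the tertiary C4–O bond; C5 of the C5=C10 alkene attacks C4 from the side opposite to oxygen, C9 of the allylsilane captures the developing C10 cation, and the β-silyl cation at C8 gives up Me3Si to chloride, so only the exocyclic C8=C17 alkene is left. The closest known reaction type is the Lewis-acid epoxy-polyene cyclisation terminated by an allylsilane. Ring A closes 6-endo at both the epoxide and the C5=C10 alkene, and ring B closes 6-endo at the C8=C9 alkene, each through a chair-like fold. C4 is set by inversion, and since CH2OBn is trans to the chain on the epoxide it becomes equatorial (α) and CH3 axial (β); C5 and C10 follow from anti addition across the E alkene (5α-H, 10β-CH3, trans fusion); C9 follows from the allylsilane geometry (C7 trans to C11, which is Z by the sequence rule because CH2Si outranks C7), which places C11 equatorial (β, 9α-H). The absolute sense comes from C3, whose C–O bond is kept and lies equatorial (3β) in the fold. The step needs the epoxide to ionise before the allylic silyl ether, which the higher Lewis basicity of the epoxide/benzyl ether pair, the poor donor ability of the OTBS oxygen and the low temperature should secure, and it needs cleavage at C4 rather than C3, which the tertiary nature of C4 secures.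

Step 12
Reactants: 16 3β-alcohol
Product: 17 3-O-(imidazol-1-ylthiocarbonyl) derivative of 16
Conditions: 1,1'-thiocarbonyldiimidazole, DMAP (cat.), ClCH2CH2Cl, 80 °C
Reagents that add atoms: 1,1'-thiocarbonyldiimidazole, S=C(n1ccnc1)n1ccnc1
Why: Thioacylation of the equatorial 3β-alcohol needs no strong base and gives the radical precursor for deoxygenation.

Step 13
Reactants: 17 thiocarbonylimidazolide
Product: 18 18-benzyloxy-11-(tert-butyldimethylsilyloxy)-12,13,14,15,16-pentanorlabd-8(17)-ene
Conditions: Bu3SnH, AIBN (cat.), toluene, 110 °C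
Reagents that add atoms: none
Why: Barton–McCombie deoxygenation: the stannyl radical adds to sulfur, the C3–O bond fragments, and the secondary C3 radical, too remote from C8=C17 to cyclise, takes hydrogen from the stannane.

Step 14
Reactants: 18 exocyclic alkene
Product: 19 8α,17-epoxide of 18 (oxygen α, C17 β on C8)
Conditions: m-CPBA, NaHCO3, CH2Cl2, 0 °C
Reagents that add atoms: m-chloroperbenzoic acid, OOC(=O)c1cccc(Cl)c1
Why: In this Prilezhaev epoxidation the β face of C8=C17 is screened by the axial C20 methyl group, so the peracid should add from the α face and place oxygen α (equatorial) and C17 β (axial) on C8.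

Step 15
Reactants: 19 8α,17-epoxide
Product: 20 18-benzyloxy-11-(tert-butyldimethylsilyloxy)-12,13,14,15,16-pentanorlabdan-8α-ol
Conditions: LiEt3BH, THF, 0 °C to rt; then H2O
Reagents that add atoms: none
Why: Triethylborohydride opens the spiro epoxide by SN2 attack at the unsubstituted C17, the C8–O bond is untouched, and C8 therefore keeps 8α-OH with C17 as the axial β methyl group.

Step 16
Reactants: 20 8α-alcohol
Product: 21 8α-O-triethylsilyl ether of 20
Conditions: TESOTf, 2,6-lutidine, CH2Cl2, 0 °C
Reagents that add atoms: triethylsilyl triflate, CC[Si](CC)(CC)OS(=O)(=O)C(F)(F)F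
Why: Silyl triflate silylation covers the hindered tertiary alcohol, which would otherwise form its own hypoiodite in step 18.

Step 17
Reactants: 21 benzyl ether
Product: 22 11-(tert-butyldimethylsilyloxy)-8α-(triethylsilyloxy)-12,13,14,15,16-pentanorlabdan-18-ol
Conditions: H2 (1 atm), Pd/C, EtOAc, rt
Reagents that add atoms: none
Why: Hydrogenolysis cleaves only the benzyl ether now that no alkene is left, and silyl ethers are stable in ethyl acetate.

Step 18
Reactants: 22 C18 alcohol
Product: 24 6α,18-epoxy-11-(tert-butyldimethylsilyloxy)-8α-(triethylsilyloxy)-12,13,14,15,16-pentanorlabdane, via C18 hypoiodite 23 (not isolated)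
Conditions: PhI(OAc)2, I2, cyclohexane, visible light, rt
Reagents that add atoms: iodine, [I][I] (iodine atom of 23 only)
Why: Suárez hypoiodite reaction: the C18 alkoxy radical on the equatorial arm of C4 lies peri to the equatorial C6–Hα and abstracts it through a six-membered transition state, and the iodide formed at C6 is displaced by O18, so the tether can place oxygen only on the α face of C6.

Step 19
Reactants: 24 6α,18-ether
Product: 25 11-(tert-butyldimethylsilyloxy)-8α-(triethylsilyloxy)-12,13,14,15,16-pentanorlabdan-18,6α-olide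
Conditions: RuCl3 hydrate (cat.), NaIO4, CCl4/MeCN/H2O, rt
Reagents that add atoms: sodium periodate (oxygen donor relayed by RuO4), [Na+].[O-]I(=O)(=O)=O
Why: Ruthenium tetroxide oxidation of a cyclic ether attacks the O–CH2 group (C18) in preference to the O–CH group (C6), as in the classical ether-to-lactone sequel of hypoiodite reactions, and the substrate holds no arene or alkene.

Step 20
Reactants: 25 bis-silyl lactone
Product: 26 8α,11-dihydroxy-12,13,14,15,16-pentanorlabdan-18,6α-olide
Conditions: Bu4NF, THF, rt to 50 °C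
Reagents that add atoms: none
Why: Fluoride cleaves both silyl ethers while the non-enolisable lactone stays closed.

Step 21
Reactants: 26 dihydroxy lactone
Product: 28 methyl 6α,8α,11-trihydroxy-12,13,14,15,16-pentanorlabdan-18-oate, via potassium carboxylate 27 (not isolated)
Conditions: KOH (1.1 equiv), MeOH/H2O, 70 °C; evaporate to dryness; MeI, DMF, rt
Reagents that add atoms: potassium hydroxide, [K+].[OH-]; methyl iodide, IC
Why: Saponification of the strained peri lactone and SN2 methylation of the carboxylate salt avoid the free hydroxy acid, which would close back to the lactone, and leave C6 untouched.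

Step 22
Reactants: 28 triol ester
Product: 29 methyl 6α,8α-dihydroxy-11-oxo-12,13,14,15,16-pentanorlabdan-18-oate
Conditions: TEMPO (cat.), PhI(OAc)2, CH2Cl2, rt
Reagents that add atoms: none
Why: Oxoammonium (TEMPO) oxidation is governed by steric access, so the primary C11 alcohol should react before the hindered, hydrogen-bonded 6α-alcohol, and the tertiary 8α-alcohol cannot react.

Step 23
Reactants: 29 dihydroxy aldehyde
Product: 30 methyl 11-oxo-6α,8α-bis(triethylsilyloxy)-12,13,14,15,16-pentanorlabdan-18-oate
Conditions: TESOTf, 2,6-lutidine, CH2Cl2, −78 to 0 °C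
Reagents that add atoms: triethylsilyl triflate, CC[Si](CC)(CC)OS(=O)(=O)C(F)(F)F
Why: Silyl triflate silylation covers both alcohols and so blocks retro-aldol cleavage of the β-hydroxy aldehyde and alkoxide attack on the C18 ester in the basic steps that follow.

Step 24
Reactants: 30 bis-silyl aldehyde
Product: 31 methyl 6α,8α-bis(triethylsilyloxy)-13,14,15,16-tetranorlabd-11-en-18-oate
Conditions: MePPh3Br, KHMDS, THF, −78 °C to rt
Reagents that add atoms: methyltriphenylphosphonium bromide, C[P+](c1ccccc1)(c1ccccc1)c1ccccc1.[Br-]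
Why: Wittig methylenation with the small non-stabilised ylide should reach the hindered aldehyde faster than it deprotonates C9, whose equatorial substituent is in any case the stable one, and the neopentyl-type ester is inert.

Step 25
Reactants: 32 but-2-yn-1-ol
Product: 34 (E)-3-iodobut-2-en-1-ol, via alkenylzirconocene 33 (not isolated)
Conditions: Cp2Zr(H)Cl (2.2 equiv), THF, rt to 40 °C; I2, −78 to 0 °C; then H2O
Reagents that add atoms: iodine, [I][I]; Cp2Zr(H)Cl, [H-].[Cl-].[Zr+4].c1cc[cH-]c1.c1cc[cH-]c1 (zirconium units of 33 only)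
Why: Syn hydrozirconation with excess Schwartz reagent equilibrates zirconium to C3, the carbon remote from the zirconium alkoxide, and iodinolysis goes with retention to give the E iodide.

Step 26
Reactants: 31 terminal alkene; 34 (E)-3-iodobut-2-en-1-ol
Product: 36 methyl (13E)-15-hydroxy-6α,8α-bis(triethylsilyloxy)labd-13-en-18-oate, via B-alkyl-9-BBN adduct 35 (not isolated)
Conditions: 9-BBN-H, THF, rt to 50 °C; then 34, Pd(dppf)Cl2 (cat.), AsPh3 (cat.), aq K3PO4, DMF, rt
Reagents that add atoms: 9-BBN-H, [H]B1C2CCCC1CCC2 (boron unit of 35 only)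
Why: 9-BBN adds to the terminal carbon of the monosubstituted alkene without touching the ester, and the B-alkyl Suzuki–Miyaura coupling forms C12–C13 with retention of the iodide geometry, which gives the 13E alkene.

Step 27
Reactants: 36 (13E)-allylic alcohol
Product: 37 methyl (13S,14S)-13,14-epoxy-15-hydroxy-6α,8α-bis(triethylsilyloxy)labdan-18-oate
Conditions: Ti(O-i-Pr)4, L-(+)-diethyl tartrate, t-BuOOH, 4 Å MS, CH2Cl2, −20 °C
Reagents that add atoms: tert-butyl hydroperoxide, CC(C)(C)OO
Why: Sharpless asymmetric epoxidation is reagent-controlled here because the ring stereocentres are remote, and L-(+)-tartrate should convert this geraniol-type (E)-allylic alcohol to the (13S,14S)-epoxide.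

Step 28
Reactants: 37 epoxy alcohol
Product: 38 methyl (13R,14S)-13-hydroperoxy-14,15-dihydroxy-6α,8α-bis(triethylsilyloxy)labdan-18-oate
Conditions: anhydrous H2O2 in Et2O (large excess), MoO2(acac)2 (cat.), 0 °C to rt
Reagents that add atoms: hydrogen peroxide, OO
Why: Molybdenum-catalysed perhydrolysis of an epoxide: the metal binds the epoxy alcohol and hydrogen peroxide attacks the tertiary C13, remote from the electron-withdrawing C15–O, from the side opposite to the epoxide oxygen, so inversion should give (13R)-OOH, while the bulky silyl ether on O8 is a poor competitor.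

Step 29
Reactants: 38 hydroperoxy diol
Product: 39 methyl (13R,14S)-14,15-dihydroxy-6α,8α-bis(triethylsilyloxy)-13-(triethylsilylperoxy)labdan-18-oate
Conditions: Et3SiCl (1.0 equiv), Et3N, CH2Cl2, −78 to −40 °C
Reagents that add atoms: chlorotriethylsilane, CC[Si](CC)(CC)Cl
Why: Chemoselective silylation: the hydroperoxide is some three pK units more acidic than an alcohol and its anion is an α-effect nucleophile, so with one equivalent of chlorosilane and only triethylamine as base it should react before the diol.

Step 30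
Reactants: 39 silylperoxy diol
Product: 40 methyl (13R)-14-oxo-6α,8α-bis(triethylsilyloxy)-13-(triethylsilylperoxy)-15-norlabdan-18-oate
Conditions: NaIO4 on silica gel, CH2Cl2, 0 °C to rt
Reagents that add atoms: none
Why: Malaprade glycol cleavage needs only the free 14,15-diol, removes C15 as formaldehyde and leaves the quaternary C13 untouched, and the supported reagent keeps bulk water away from the silyl peroxide.

Step 31
Reactants: 40 α-silylperoxy aldehyde
Product: 41 methyl (13R)-6α,8α-bis(triethylsilyloxy)-13-(triethylsilylperoxy)labd-14-en-18-oate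
Conditions: MePPh3Br, KHMDS, THF, −78 °C
Reagents that add atoms: methyltriphenylphosphonium bromide, C[P+](c1ccccc1)(c1ccccc1)c1ccccc1.[Br-]
Why: Wittig methylenation of a non-enolisable α-peroxy aldehyde, a reaction type known for protected hydroperoxides, is fast at low temperature, where the ylide should not attack the O–O bond.

Step 32
Reactants: 42 methyl propiolate; 43 (E)-crotonaldehyde
Product: 45 racemic methyl (5E)-4-hydroxyhept-5-en-2-ynoate, via lithium methyl propiolate 44 (not isolated)
Conditions: 42, LDA, THF, −78 °C; then 43; AcOH quench at −78 °C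
Reagents that add atoms: lithium diisopropylamide, [Li+].CC(C)[N-]C(C)C (lithium of 44 only)
Why: 1,2-Addition of the lithium acetylide of methyl propiolate to the enal at −78 °C, where the acetylide is stable, gives the racemic carbinol.

Step 33
Reactants: 45 racemic carbinol
Product: 46 methyl (5E)-4-oxohept-5-en-2-ynoate
Conditions: MnO2 (activated), CH2Cl2, rt
Reagents that add atoms: none
Why: Manganese dioxide oxidises the doubly activated (allylic and propargylic) alcohol under neutral conditions.

Step 34
Reactants: 46 enynone ester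
Product: 47 methyl (4S,5E)-4-hydroxyhept-5-en-2-ynoate
Conditions: (S)-Alpine-Borane (B-isopinocampheyl-9-BBN from (−)-α-pinene), neat, rt; then HOCH2CH2NH2, Et2O
Reagents that add atoms: none
Why: Midland reduction: the alkynyl group acts as the small substituent in the boat-like hydride transfer, and the reagent from (−)-α-pinene, which turns alkyl alkynyl ketones into (S)-carbinols, should set future C5' as S, γ-oxo alkynoates being especially fast substrates.

Step 35
Reactants: 47 (S)-hydroxy alkynoate
Product: 49 (5S)-4-methyl-5-[(E)-prop-1-enyl]furan-2(5H)-one, via open (Z)-hydroxy enoate 48 (not isolated)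
Conditions: Me2CuLi (from MeLi and CuI, 2.2 equiv), THF, −78 °C; aq NH4Cl at −78 °C, then rt
Reagents that add atoms: lithium dimethylcuprate, [Li+].C[Cu-]C
Why: Syn carbocupration of the alkynoate puts the new methyl group cis to hydrogen and hence the carbinol carbon cis to the ester, so 48 lactonises on work-up without touching the C5'–O bond, and the cold quench limits base-induced epimerisation.

Step 36
Reactants: 41 vinyl silyl peroxide; 49 (S)-butenolide
Product: 50 tris(triethylsilyl) derivative of the target (6α-OTES; 8α-OTES; 13-OOTES; 14E)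
Conditions: second-generation Hoveyda–Grubbs catalyst RuCl2(SIMes)(=CH-C6H4-2-O-i-Pr) (cat.), 49 (excess), CH2Cl2, 40 °C
Reagents that add atoms: none
Why: Olefin cross metathesis: the vinyl group next to the quaternary C13 does not homodimerise and the allylic-ester-type partner dimerises only slowly, so the cross product should dominate and form as the E alkene for steric reasons, and silyl or dialkyl peroxides are tolerated by ruthenium alkylidenes under neutral conditions.

Step 37
Reactants: 50 tris-silyl derivative
Product: 51 target CNP0128148.1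
Conditions: HF·pyridine, pyridine, THF, 0 °C to rt
Reagents that add atoms: none
Why: Buffered fluoride-mediated desilylation removes the three triethylsilyl groups under weakly acidic conditions that should neither epimerise C5' nor trigger Hock cleavage of the tertiary allylic hydroperoxide.

**Compound list**
1 | geranyl acetate | CC(C)=CCC/C(C)=C/COC(C)=O | starting material
2 | (2E,6E)-8-hydroxygeranyl acetate | OC/C(C)=C/CC/C(C)=C/COC(C)=O | intermediate
3 | (2S,3S)-epoxy alcohol acetate | OC[C@]1(C)O[C@H]1CC/C(C)=C/COC(C)=O | intermediate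
4 | benzyl ether acetate | c1ccccc1COC[C@]1(C)O[C@H]1CC/C(C)=C/COC(C)=O | intermediate
5 | epoxy benzyl ether allylic alcohol | c1ccccc1COC[C@]1(C)O[C@H]1CC/C(C)=C/CO | intermediate
6 | allylic mesylate (not isolated) | c1ccccc1COC[C@]1(C)O[C@H]1CC/C(C)=C/COS(C)(=O)=O | intermediate
7 | allylic bromide | c1ccccc1COC[C@]1(C)O[C@H]1CC/C(C)=C/CBr | intermediate
8 | methyl acetoacetate | COC(=O)CC(C)=O | starting material
9 | sodium lithium dianion of methyl acetoacetate (not isolated) | [Na+].[Li+].[CH2-]C(=O)[CH-]C(=O)OC | intermediate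
10 | epoxy β-keto ester | c1ccccc1COC[C@]1(C)O[C@H]1CC/C(C)=C/CCC(=O)CC(=O)OC | intermediate
11 | (2Z,6E)-enol phosphate | c1ccccc1COC[C@]1(C)O[C@H]1CC/C(C)=C/CC/C(OP(=O)(OCC)OCC)=C/C(=O)OC | intermediate
12 | (trimethylsilyl)methylmagnesium chloride | C[Si](C)(C)C[Mg]Cl | starting material
13 | (2Z,6E)-allylsilane ester | c1ccccc1COC[C@]1(C)O[C@H]1CC/C(C)=C/CC/C(C[Si](C)(C)C)=C/C(=O)OC | intermediate
14 | (2Z,6E)-allylsilane allylic alcohol | c1ccccc1COC[C@]1(C)O[C@H]1CC/C(C)=C/CC/C(C[Si](C)(C)C)=C/CO | intermediate
15 | (2Z,6E)-epoxy diene allylsilane TBS ether (cyclisation precursor) | c1ccccc1COC[C@]1(C)O[C@H]1CC/C(C)=C/CC/C(C[Si](C)(C)C)=C/CO[Si](C)(C)C(C)(C)C | intermediate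
16 | 18-benzyloxy-11-(TBS-oxy)-12,13,14,15,16-pentanorlabd-8(17)-en-3β-ol | c1ccccc1COC[C@]1(C)[C@@H](O)CC[C@@]2(C)[C@H]1CCC(=C)[C@@H]2CO[Si](C)(C)C(C)(C)C | intermediate
17 | 3-O-(imidazol-1-ylthiocarbonyl) derivative of 16 | c1ccccc1COC[C@]1(C)[C@@H](OC(=S)n3ccnc3)CC[C@@]2(C)[C@H]1CCC(=C)[C@@H]2CO[Si](C)(C)C(C)(C)C | intermediate
18 | 3-deoxy 8(17)-ene | c1ccccc1COC[C@]1(C)CCC[C@@]2(C)[C@H]1CCC(=C)[C@@H]2CO[Si](C)(C)C(C)(C)C | intermediate
19 | 8α,17-epoxide | c1ccccc1COC[C@]1(C)CCC[C@@]2(C)[C@H]1CC[C@@]3(OC3)[C@@H]2CO[Si](C)(C)C(C)(C)C | intermediate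
20 | 8α-alcohol | c1ccccc1COC[C@]1(C)CCC[C@@]2(C)[C@H]1CC[C@@](C)(O)[C@@H]2CO[Si](C)(C)C(C)(C)C | intermediate
21 | 8α-OTES benzyl ether | c1ccccc1COC[C@]1(C)CCC[C@@]2(C)[C@H]1CC[C@@](C)(O[Si](CC)(CC)CC)[C@@H]2CO[Si](C)(C)C(C)(C)C | intermediate
22 | C18 alcohol | OC[C@]1(C)CCC[C@@]2(C)[C@H]1CC[C@@](C)(O[Si](CC)(CC)CC)[C@@H]2CO[Si](C)(C)C(C)(C)C | intermediate
23 | C18 hypoiodite (not isolated) | IOC[C@]1(C)CCC[C@@]2(C)[C@H]1CC[C@@](C)(O[Si](CC)(CC)CC)[C@@H]2CO[Si](C)(C)C(C)(C)C | intermediate
24 | 6α,18-ether | C3[C@]1(C)CCC[C@@]2(C)[C@H]1[C@@H](O3)C[C@@](C)(O[Si](CC)(CC)CC)[C@@H]2CO[Si](C)(C)C(C)(C)C | intermediate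
25 | 18,6α-lactone (8α-OTES, 11-OTBS) | O=C3[C@]1(C)CCC[C@@]2(C)[C@H]1[C@@H](O3)C[C@@](C)(O[Si](CC)(CC)CC)[C@@H]2CO[Si](C)(C)C(C)(C)C | intermediate
26 | 8α,11-dihydroxy 18,6α-lactone | O=C3[C@]1(C)CCC[C@@]2(C)[C@H]1[C@@H](O3)C[C@@](C)(O)[C@@H]2CO | intermediate
27 | potassium 6α,8α,11-trihydroxy-18-oate (not isolated) | [K+].[O-]C(=O)[C@]1(C)CCC[C@@]2(C)[C@H]1[C@@H](O)C[C@@](C)(O)[C@@H]2CO | intermediate
28 | methyl 6α,8α,11-trihydroxy-12,13,14,15,16-pentanorlabdan-18-oate | COC(=O)[C@]1(C)CCC[C@@]2(C)[C@H]1[C@@H](O)C[C@@](C)(O)[C@@H]2CO | intermediate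
29 | 11-aldehyde diol | COC(=O)[C@]1(C)CCC[C@@]2(C)[C@H]1[C@@H](O)C[C@@](C)(O)[C@@H]2C=O | intermediate
30 | 6α,8α-bis-OTES 11-aldehyde | COC(=O)[C@]1(C)CCC[C@@]2(C)[C@H]1[C@@H](O[Si](CC)(CC)CC)C[C@@](C)(O[Si](CC)(CC)CC)[C@@H]2C=O | intermediate
31 | 11-ene (vinyl on C9) | COC(=O)[C@]1(C)CCC[C@@]2(C)[C@H]1[C@@H](O[Si](CC)(CC)CC)C[C@@](C)(O[Si](CC)(CC)CC)[C@@H]2C=C | intermediate
32 | but-2-yn-1-ol | CC#CCO | starting material
33 | (E)-alkenylzirconocene zirconium alkoxide (not isolated) | C/[C-]=C\C[O-].[Zr+4].[Zr+4].[Cl-].[Cl-].c1cc[cH-]c1.c1cc[cH-]c1.c1cc[cH-]c1.c1cc[cH-]c1 | intermediate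
34 | (E)-3-iodobut-2-en-1-ol | C/C(I)=C\CO | intermediate
35 | 12-(9-borabicyclo[3.3.1]nonan-9-yl) adduct of 31 (not isolated) | COC(=O)[C@]1(C)CCC[C@@]2(C)[C@H]1[C@@H](O[Si](CC)(CC)CC)C[C@@](C)(O[Si](CC)(CC)CC)[C@@H]2CCB3C4CCCC3CCC4 | intermediate
36 | (13E)-15-hydroxy labdenoate | COC(=O)[C@]1(C)CCC[C@@]2(C)[C@H]1[C@@H](O[Si](CC)(CC)CC)C[C@@](C)(O[Si](CC)(CC)CC)[C@@H]2CC/C(C)=C/CO | intermediate
37 | (13S,14S)-13,14-epoxy-15-ol | COC(=O)[C@]1(C)CCC[C@@]2(C)[C@H]1[C@@H](O[Si](CC)(CC)CC)C[C@@](C)(O[Si](CC)(CC)CC)[C@@H]2CC[C@]3(C)O[C@H]3CO | intermediate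
38 | (13R,14S)-13-hydroperoxy-14,15-diol | COC(=O)[C@]1(C)CCC[C@@]2(C)[C@H]1[C@@H](O[Si](CC)(CC)CC)C[C@@](C)(O[Si](CC)(CC)CC)[C@@H]2CC[C@](C)([C@@H](O)CO)OO | intermediate
39 | (13R,14S)-13-(triethylsilylperoxy)-14,15-diol | COC(=O)[C@]1(C)CCC[C@@]2(C)[C@H]1[C@@H](O[Si](CC)(CC)CC)C[C@@](C)(O[Si](CC)(CC)CC)[C@@H]2CC[C@](C)([C@@H](O)CO)OO[Si](CC)(CC)CC | intermediate
40 | (13R)-13-(triethylsilylperoxy)-14-aldehyde | COC(=O)[C@]1(C)CCC[C@@]2(C)[C@H]1[C@@H](O[Si](CC)(CC)CC)C[C@@](C)(O[Si](CC)(CC)CC)[C@@H]2CC[C@](C)(C=O)OO[Si](CC)(CC)CC | intermediate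
41 | (13R)-13-(triethylsilylperoxy)labd-14-enoate | COC(=O)[C@]1(C)CCC[C@@]2(C)[C@H]1[C@@H](O[Si](CC)(CC)CC)C[C@@](C)(O[Si](CC)(CC)CC)[C@@H]2CC[C@](C)(C=C)OO[Si](CC)(CC)CC | intermediate
42 | methyl propiolate | C#CC(=O)OC | starting material
43 | (E)-crotonaldehyde | C/C=C/C=O | starting material
44 | lithium methyl propiolate (not isolated) | [Li+].[C-]#CC(=O)OC | intermediate
45 | racemic methyl (5E)-4-hydroxyhept-5-en-2-ynoate | C/C=C/C(O)C#CC(=O)OC | intermediate
46 | methyl (5E)-4-oxohept-5-en-2-ynoate | C/C=C/C(=O)C#CC(=O)OC | intermediate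
47 | methyl (4S,5E)-4-hydroxyhept-5-en-2-ynoate | C/C=C/[C@H](O)C#CC(=O)OC | intermediate
48 | methyl (2Z,4S,5E)-4-hydroxy-3-methylhepta-2,5-dienoate (not isolated) | C/C=C/[C@H](O)/C(C)=C\C(=O)OC | intermediate
49 | (5S)-4-methyl-5-[(E)-prop-1-enyl]furan-2(5H)-one | C/C=C/[C@@H]1OC(=O)C=C1C | intermediate
50 | tris(triethylsilyl) derivative of the target | COC(=O)[C@]1(C)CCC[C@@]2(C)[C@H]1[C@@H](O[Si](CC)(CC)CC)C[C@@](C)(O[Si](CC)(CC)CC)[C@@H]2CC[C@](C)(/C=C/[C@@H]3OC(=O)C=C3C)OO[Si](CC)(CC)CC | intermediate
51 | CNP0128148.1 | COC(=O)[C@]1(C)CCC[C@@]2(C)[C@H]1[C@@H](O)C[C@@](C)(O)[C@@H]2CC[C@](C)(/C=C/[C@@H]1OC(=O)C=C1C)OO | target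

**Step count**
- Total: 37 steps.
- Longest linear sequence: 32 steps (steps 1–24, 26–31, 36 and 37).

**The three steps most likely to fail**

**Step 11 (cascade).**
- Risk: the cascade may stop after ring A. The activated epoxide may rearrange by hydride shift. The Lewis acid may ionise the allylic silyl ether, so that silyloxide and Me3Si are lost in a vinylogous Peterson-type elimination.
- Fallback: the same two bonds are formed, but the enol of the β-keto ester replaces the allylsilane as the terminating nucleophile. The fallback sets out from 10. SnCl4 in CH2Cl2 at −78 °C should open the epoxide at C4 and close rings A and B onto the enol carbon C9, giving the 3β-hydroxy-8-oxo ester F1 with the ester equatorial after equilibration. Non-basic Lombardo methylenation (Zn, CH2Br2, TiCl4) converts it to the 8(17)-methylene ester F2. LiAlH4 then gives the 3β,11-diol F3. Silylation of the primary alcohol alone (TBSCl, imidazole, one equivalent) comes back to the route at 16.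

**Step 18 (C6–H functionalisation).**
- Risk: the C18 alkoxy radical may fragment with loss of the C18 carbon instead of abstracting hydrogen, or the hydrogen transfer may be too slow.
- Fallback: an amidyl radical, which cannot fragment in this way, is used instead, and it delivers the lactone directly. The fallback sets out from 22. TEMPO/PhI(OAc)2 in aqueous MeCN gives the 18-carboxylic acid F4. Oxalyl chloride with catalytic DMF gives the acid chloride F5, and ammonia gives the primary amide F6. Photolysis with PhI(OAc)2 and I2 (Hofmann–Löffler–Freytag-type 1,5-hydrogen transfer from C6–Hα to nitrogen, then closure through the amide oxygen) gives the iminolactone F7. Mild aqueous acid hydrolyses F7 and brings the sequence back to the route at 25, so step 19 is no longer needed.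

**Step 28 (perhydrolysis).**
- Risk: the opening may take on carbocation character and erode the configuration at C13. Attack may occur at C14. O8 may capture C13 after loss of its silyl group.
- Fallback: the hydroperoxide is introduced by a Schenck ene reaction and the isomers are separated. The fallback sets out from 31 through borane 35. Suzuki–Miyaura coupling with commercial (E)-2-bromobut-2-ene under the conditions of step 26 gives the 15-deoxy (13E)-alkene F8. Photooxygenation (O2, tetraphenylporphyrin, visible light, CH2Cl2, −20 °C) abstracts hydrogen from C15 on the more crowded side of the alkene. This reaction is not face-selective, so the (13R)-13-hydroperoxy-14-ene F9 has to be separated from its isomers by chromatography. Silylation as in step 29 comes back to the route at 41.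

**Further compounds**
F1 | step 11 | methyl 18-benzyloxy-3β-hydroxy-8-oxo-12,13,14,15,16,17-hexanorlabdan-11-oate | c1ccccc1COC[C@]1(C)[C@@H](O)CC[C@@]2(C)[C@H]1CCC(=O)[C@@H]2C(=O)OC
F2 | step 11 | methyl 18-benzyloxy-3β-hydroxy-12,13,14,15,16-pentanorlabd-8(17)-en-11-oate | c1ccccc1COC[C@]1(C)[C@@H](O)CC[C@@]2(C)[C@H]1CCC(=C)[C@@H]2C(=O)OC
F3 | step 11 | 18-benzyloxy-12,13,14,15,16-pentanorlabd-8(17)-ene-3β,11-diol | c1ccccc1COC[C@]1(C)[C@@H](O)CC[C@@]2(C)[C@H]1CCC(=C)[C@@H]2CO
F4 | step 18 | 11-(TBS-oxy)-8α-(TES-oxy)-12,13,14,15,16-pentanorlabdan-18-oic acid | OC(=O)[C@]1(C)CCC[C@@]2(C)[C@H]1CC[C@@](C)(O[Si](CC)(CC)CC)[C@@H]2CO[Si](C)(C)C(C)(C)C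
F5 | step 18 | acid chloride of F4 | ClC(=O)[C@]1(C)CCC[C@@]2(C)[C@H]1CC[C@@](C)(O[Si](CC)(CC)CC)[C@@H]2CO[Si](C)(C)C(C)(C)C
F6 | step 18 | primary 18-amide | NC(=O)[C@]1(C)CCC[C@@]2(C)[C@H]1CC[C@@](C)(O[Si](CC)(CC)CC)[C@@H]2CO[Si](C)(C)C(C)(C)C
F7 | step 18 | 18,6α-iminolactone | N=C3[C@]1(C)CCC[C@@]2(C)[C@H]1[C@@H](O3)C[C@@](C)(O[Si](CC)(CC)CC)[C@@H]2CO[Si](C)(C)C(C)(C)C
F8 | step 28 | methyl (13E)-6α,8α-bis(triethylsilyloxy)labd-13-en-18-oate | COC(=O)[C@]1(C)CCC[C@@]2(C)[C@H]1[C@@H](O[Si](CC)(CC)CC)C[C@@](C)(O[Si](CC)(CC)CC)[C@@H]2CC/C(C)=C/C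
F9 | step 28 | methyl (13R)-13-hydroperoxy-6α,8α-bis(triethylsilyloxy)labd-14-en-18-oate | COC(=O)[C@]1(C)CCC[C@@]2(C)[C@H]1[C@@H](O[Si](CC)(CC)CC)C[C@@](C)(O[Si](CC)(CC)CC)[C@@H]2CC[C@](C)(C=C)OO
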